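**Retrosynthetic overview**
- The route rests on the C13 carbinol that sits on the methyl-bearing C12 of the E-C11=C12 alkene in the 14-membered ring. The target 26 comes from the 13-O-silyl macrocycle 24, and 24 from ynal 23 by nickel-catalysed reductive alkyne–aldehyde macrocyclisation. This forms C12–C13, the C13 centre, the E-alkene and the carbocycle.
- Ynal 23 comes from allyl butenolide 21 by cleavage of the C1 allyl group. 21 comes from a Still–Gennari olefination (Z-C7=C8) of butenolide aldehyde 16 with pentynyl phosphonate 20, made from pent-3-yn-1-ol.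
- The butenolide (C1, C2, lactone) comes from the (S)-propargylic alcohol 11 by alkoxide-directed anti-allylmagnesiation and CO2 capture. C2 is set by CBS reduction of ynone 10.
- Geranyl acetate supplies C2–C7 with the E-C3=C4 alkene, through epoxidation and periodate cleavage.
- Ring order: butenolide first (step 8), then the 14-membered ring (step 15).

Key step: step 15

Remark: ring atoms are numbered C1 (butenolide β-carbon), C2 (lactone O–CH), C3=C4(Me), C5, C6, C7=C8(CO2Me), C9, C10, C11=C12(Me), C13, C14. Compounds 2, 3, 20 and 22 are carried as mixtures at centres that are later destroyed.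

**Route**

Step 1
Reactants: 1 geranyl acetate
Product: 2 (2E)-5-(3,3-dimethyloxiran-2-yl)-3-methylpent-2-en-1-yl acetate
Conditions: mCPBA (1.05 equiv), NaHCO3, CH2Cl2, 0 °C
Reagents that add atoms: mCPBA, O=C(OO)c1cccc(Cl)c1
Why: Prilezhaev epoxidation should go to the electron-rich 6,7-alkene, because the 2,3-alkene is deactivated by the allylic acetate.

Step 2
Reactants: 2 epoxygeranyl acetate
Product: 4 (2E)-3-methyl-6-oxohex-2-en-1-yl acetate, via glycol 3 (not isolated)
Conditions: H5IO6 (1.2 equiv), THF/H2O, 0 °C → rt
Reagents that add atoms: water, O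
Why: Acidic opening of the epoxide to the glycol and Malaprade glycol cleavage in one flask should give the C7 aldehyde and acetone without touching the allylic acetate or the E-alkene.

Step 3
Reactants: 4 acetoxy aldehyde
Product: 6 (2E)-6,6-dimethoxy-3-methylhex-2-en-1-ol, via acetoxy acetal 5 (not isolated)
Conditions: HC(OMe)3, PPTS (cat.), MeOH, rt; then K2CO3, rt
Reagents that add atoms: trimethyl orthoformate, COC(OC)OC; methanol, CO
Why: Acid-catalysed acetalisation masks the future C7 aldehyde for the organomagnesium steps, and base-mediated methanolysis then frees the allylic alcohol in the same flask.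

Step 4
Reactants: 6 hydroxy acetal
Product: 7 (2E)-6,6-dimethoxy-3-methylhex-2-enal
Conditions: activated MnO2 (excess), CH2Cl2, rt
Reagents that add atoms: none
Why: MnO2 oxidises the allylic alcohol selectively and should keep the E geometry of the enal.

Step 5
Reactants: 7 enal; 8 1-propynylmagnesium bromide
Product: 9 racemic (5E)-9,9-dimethoxy-6-methylnon-5-en-2-yn-4-ol
Conditions: THF, −78 → 0 °C; sat. aq. NH4Cl
Reagents that add atoms: none
Why: Grignard 1,2-addition to the enal builds the C2 carbinol carbon with its methyl-capped alkyne; the configuration is set in step 7.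

Step 6
Reactants: 9 racemic carbinol
Product: 10 (5E)-9,9-dimethoxy-6-methylnon-5-en-2-yn-4-one
Conditions: activated MnO2 (excess), CH2Cl2, rt
Reagents that add atoms: none
Why: The alcohol is both allylic and propargylic, so MnO2 should oxidise it under neutral conditions that leave the acetal and the E-alkene alone.

Step 7
Reactants: 10 ynone
Product: 11 (4S,5E)-9,9-dimethoxy-6-methylnon-5-en-2-yn-4-ol
Conditions: (S)-Me-CBS oxazaborolidine (0.3 equiv), catecholborane (1.8 equiv), toluene, −78 °C; MeOH quench, aq. NaOH wash
Reagents that add atoms: none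
Why: In this Corey–Bakshi–Shibata reduction the ketone should bind boron anti to the branched alkenyl arm (large group) and syn to the slim propynyl group (small group), so hydride is delivered to the face that gives the (S)-carbinol, the future C2.

Step 8
Reactants: 11 (S)-propargylic alcohol; 12 allylmagnesium bromide
Product: 15 (5S)-5-[(1E)-5,5-dimethoxy-2-methylpent-1-en-1-yl]-3-methyl-4-(prop-2-en-1-yl)furan-2(5H)-one, via oxamagnesacycle 13 (not isolated), via Z-hydroxy acid 14 (not isolated)
Conditions: 12 (4 equiv), Et2O/THF, 0 → 45 °C; CO2 (gas), −20 °C → rt; 10% aq. citric acid, rt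
Reagents that add atoms: carbon dioxide, O=C=O
Why: In this alkoxide-directed anti-carbomagnesiation the magnesium alkoxide delivers allyl to the proximal alkyne carbon and holds the new C–Mg bond in a five-membered chelate cis to C2, so carboxylation with retention and acidification close the butenolide while C2 is untouched.

Step 9
Reactants: 15 butenolide acetal
Product: 16 (4E)-4-methyl-5-[(2S)-4-methyl-5-oxo-3-(prop-2-en-1-yl)-2,5-dihydrofuran-2-yl]pent-4-enal
Conditions: AcOH/THF/H2O (3:1:1), rt
Reagents that add atoms: water, O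
Why: Mild acid hydrolysis of the acyclic dimethyl acetal should free the C7 aldehyde without affecting the lactone, the allyl group or C2.

Step 10
Reactants: 17 pent-3-yn-1-ol
Product: 18 5-iodopent-2-yne
Conditions: I2, PPh3, imidazole, CH2Cl2, 0 °C → rt
Reagents that add atoms: iodine, II
Why: Appel-type iodination converts the primary alcohol into the iodide and leaves the internal alkyne alone.

Step 11
Reactants: 19 methyl 2-[bis(2,2,2-trifluoroethoxy)phosphoryl]acetate; 18 5-iodopent-2-yne
Product: 20 methyl 2-[bis(2,2,2-trifluoroethoxy)phosphoryl]hept-5-ynoate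
Conditions: 19 (1.5 equiv), NaH (1.4 equiv), DMF, 0 °C; then 18 (1.0 equiv), rt → 45 °C
Reagents that add atoms: none
Why: Malonate-type C-alkylation of the sodium phosphonoacetate with the primary iodide should give the α-substituted reagent, with excess 19 holding back dialkylation.

Step 12
Reactants: 16 butenolide aldehyde; 20 phosphonate
Product: 21 methyl (2Z,6E)-6-methyl-7-[(2S)-4-methyl-5-oxo-3-(prop-2-en-1-yl)-2,5-dihydrofuran-2-yl]-2-(pent-3-yn-1-yl)hepta-2,6-dienoate
Conditions: 20 (1.3 equiv), KHMDS (1.25 equiv), 18-crown-6 (4 equiv), THF, −78 °C; then 16, −78 °C; sat. aq. NH4Cl at −78 °C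
Reagents that add atoms: none
Why: In this Still–Gennari olefination the fast, irreversible elimination from the trifluoroethyl phosphonate adduct under dissociating conditions should give the Z-enoate (ester cis to C6), and the stabilised phosphonate anion is too weak a base at −78 °C to deprotonate C2.

Step 13
Reactants: 21 allyl enoate
Product: 22 methyl (2Z,6E)-7-[(2S)-3-(2,3-dihydroxypropyl)-4-methyl-5-oxo-2,5-dihydrofuran-2-yl]-6-methyl-2-(pent-3-yn-1-yl)hepta-2,6-dienoate
Conditions: OsO4 (2 mol%), NMO (1.1 equiv), acetone/H2O, 0 °C, stopped when 21 is consumed; aq. Na2SO3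
Reagents that add atoms: N-methylmorpholine N-oxide, C[N+]1([O-])CCOCC1; water, O
Why: Catalytic osmylation should take the monosubstituted allyl alkene, because the enoate and butenolide alkenes are electron-poor and the trisubstituted C3=C4 alkene is hindered by the butenolide and deactivated by the allylic lactone oxygen, as the 2,3-alkene of geranyl esters is.

Step 14
Reactants: 22 diol
Product: 23 methyl (2Z,6E)-6-methyl-7-[(2S)-4-methyl-5-oxo-3-(2-oxoethyl)-2,5-dihydrofuran-2-yl]-2-(pent-3-yn-1-yl)hepta-2,6-dienoate
Conditions: NaIO4 on silica gel (1.5 equiv), CH2Cl2, rt; filtered, concentrated, used at once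
Reagents that add atoms: none
Why: Periodate glycol cleavage under neutral, heterogeneous conditions should release the enolisable β,γ-unsaturated aldehyde without acid or base, so it can go into step 15 unpurified.

Step 15
Reactants: 23 butenolide ynal
Product: 24 (2S,13S)-13-O-triethylsilyl macrocycle (3E,7Z,11E; methyl ester on C8)
Conditions: Ni(cod)2 (25 mol%), IMes (1,3-dimesitylimidazol-2-ylidene, 25 mol%, premixed), Et3SiH (5 equiv), THF, syringe-pump addition of 23 to a final 0.002 M, rt
Reagents that add atoms: triethylsilane, CC[SiH](CC)CC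
Why: Zerovalent nickel carrying one IMes ligand binds the C11≡C12 alkyne and the C13 aldehyde and undergoes oxidative cyclisation to an oxanickelacyclopentene, which forms the C12–C13 bond; σ-bond metathesis of the Ni–O bond with Et3SiH then puts silicon on O13 and hydride on nickel, and C–H reductive elimination at C11 with retention gives the E-alkene (H cis to C13, C13 trans to C10). The closest known reaction type is the nickel-catalysed reductive macrocyclisation of ynals with trialkylsilanes and N-heterocyclic carbene ligands. The 14-membered ring is closed in the endocyclic mode, with both alkyne carbons inside the ring (formally 14-endo-dig). The C13 centre is under substrate control: the (2S) centre fixes the face of the flat butenolide on which the C3–C11 tether runs, so C12 meets the aldehyde on C14 from that side and the (13S) silyl ether is counted on as the major epimer; this remote induction is the least secure element and a chiral carbene can reinforce it. The step needs bond formation at C12 and not C11, which the small carbene and the small methyl cap secure by keeping the larger, tether-bearing carbon on nickel; it also needs the aldehyde and C2 to survive, which the base-free silane medium and slow addition at high dilution secure.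

Step 16
Reactants: 24 silyl ether
Product: 25 16-oxosarcoglaucol, the (2S,13S)-13-hydroxy macrocycle
Conditions: HF·pyridine, pyridine, THF, 0 °C
Reagents that add atoms: none
Why: Buffered fluoride desilylation of the allylic triethylsilyl ether avoids the basic conditions that could deprotonate C2.

Step 17
Reactants: 25 alcohol
Product: 26 16-oxosarcoglaucol acetate
Conditions: Ac2O, pyridine, DMAP (cat.), CH2Cl2, 0 °C → rt
Reagents that add atoms: acetic anhydride, CC(=O)OC(C)=O
Why: DMAP-catalysed O-acylation of the secondary allylic alcohol proceeds with retention at C13 and should give the target.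

**Compound list**
1 | geranyl acetate | CC(C)=CCC/C(C)=C/COC(C)=O | starting material
2 | (2E)-5-(3,3-dimethyloxiran-2-yl)-3-methylpent-2-en-1-yl acetate (racemic) | CC1(C)OC1CC/C(C)=C/COC(C)=O | intermediate
3 | (2E)-6,7-dihydroxy-3,7-dimethyloct-2-en-1-yl acetate (racemic, not isolated) | CC(C)(O)C(O)CC/C(C)=C/COC(C)=O | intermediate
4 | (2E)-3-methyl-6-oxohex-2-en-1-yl acetate | O=CCC/C(C)=C/COC(C)=O | intermediate
5 | (2E)-6,6-dimethoxy-3-methylhex-2-en-1-yl acetate (not isolated) | COC(OC)CC/C(C)=C/COC(C)=O | intermediate
6 | (2E)-6,6-dimethoxy-3-methylhex-2-en-1-ol | COC(OC)CC/C(C)=C/CO | intermediate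
7 | (2E)-6,6-dimethoxy-3-methylhex-2-enal | COC(OC)CC/C(C)=C/C=O | intermediate
8 | 1-propynylmagnesium bromide | CC#C[Mg]Br | starting material
9 | racemic (5E)-9,9-dimethoxy-6-methylnon-5-en-2-yn-4-ol | COC(OC)CC/C(C)=C/C(O)C#CC | intermediate
10 | (5E)-9,9-dimethoxy-6-methylnon-5-en-2-yn-4-one | COC(OC)CC/C(C)=C/C(=O)C#CC | intermediate
11 | (4S,5E)-9,9-dimethoxy-6-methylnon-5-en-2-yn-4-ol | COC(OC)CC/C(C)=C/[C@H](O)C#CC | intermediate
12 | allylmagnesium bromide | C=CC[Mg]Br | starting material
13 | five-membered oxamagnesacycle from anti-allylmagnesiation of 11 (not isolated) | COC(OC)CC/C(C)=C/[C@@H]1O[Mg]C(C)=C1CC=C | intermediate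
14 | (2Z,4S,5E)-4-hydroxy-9,9-dimethoxy-2,6-dimethyl-3-(prop-2-en-1-yl)nona-2,5-dienoic acid (not isolated) | COC(OC)CC/C(C)=C/[C@H](O)/C(CC=C)=C(/C)C(=O)O | intermediate
15 | (5S)-5-[(1E)-5,5-dimethoxy-2-methylpent-1-en-1-yl]-3-methyl-4-(prop-2-en-1-yl)furan-2(5H)-one | COC(OC)CC/C(C)=C/[C@@H]1OC(=O)C(C)=C1CC=C | intermediate
16 | (4E)-4-methyl-5-[(2S)-4-methyl-5-oxo-3-(prop-2-en-1-yl)-2,5-dihydrofuran-2-yl]pent-4-enal | O=CCC/C(C)=C/[C@@H]1OC(=O)C(C)=C1CC=C | intermediate
17 | pent-3-yn-1-ol | CC#CCCO | starting material
18 | 5-iodopent-2-yne | CC#CCCI | intermediate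
19 | methyl 2-[bis(2,2,2-trifluoroethoxy)phosphoryl]acetate | COC(=O)CP(=O)(OCC(F)(F)F)OCC(F)(F)F | starting material
20 | methyl 2-[bis(2,2,2-trifluoroethoxy)phosphoryl]hept-5-ynoate (racemic) | COC(=O)C(CCC#CC)P(=O)(OCC(F)(F)F)OCC(F)(F)F | intermediate
21 | methyl (2Z,6E)-6-methyl-7-[(2S)-4-methyl-5-oxo-3-(prop-2-en-1-yl)-2,5-dihydrofuran-2-yl]-2-(pent-3-yn-1-yl)hepta-2,6-dienoate | COC(=O)/C(CCC#CC)=C\CC/C(C)=C/[C@@H]1OC(=O)C(C)=C1CC=C | intermediate
22 | methyl (2Z,6E)-7-[(2S)-3-(2,3-dihydroxypropyl)-4-methyl-5-oxo-2,5-dihydrofuran-2-yl]-6-methyl-2-(pent-3-yn-1-yl)hepta-2,6-dienoate (carbinol epimers) | COC(=O)/C(CCC#CC)=C\CC/C(C)=C/[C@@H]1OC(=O)C(C)=C1CC(O)CO | intermediate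
23 | methyl (2Z,6E)-6-methyl-7-[(2S)-4-methyl-5-oxo-3-(2-oxoethyl)-2,5-dihydrofuran-2-yl]-2-(pent-3-yn-1-yl)hepta-2,6-dienoate | COC(=O)/C(CCC#CC)=C\CC/C(C)=C/[C@@H]1OC(=O)C(C)=C1CC=O | intermediate
24 | (2S,13S)-13-O-triethylsilyl macrocycle (13-O-triethylsilyl-16-oxosarcoglaucol) | COC(=O)/C1=C\CC/C(C)=C/[C@@H]2OC(=O)C(C)=C2C[C@H](O[Si](CC)(CC)CC)/C(C)=C/CC1 | intermediate
25 | 16-oxosarcoglaucol, the (2S,13S)-13-hydroxy macrocycle | COC(=O)/C1=C\CC/C(C)=C/[C@@H]2OC(=O)C(C)=C2C[C@H](O)/C(C)=C/CC1 | intermediate
26 | 16-oxosarcoglaucol acetate | COC(=O)/C1=C\CC/C(C)=C/[C@@H]2OC(=O)C(C)=C2C[C@H](OC(C)=O)/C(C)=C/CC1 | target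

**Step count**
Total: 17 steps. Longest linear sequence: 15 steps (steps 1–9 and 12–17, from geranyl acetate).

**Three steps most likely to fail**

Step 15. The oxidative cyclisation may show low or reversed facial selectivity at C13, since the only control is remote induction from C2 across the butenolide. The fallback sets C13 by SN2 inversion instead of by induction in the ring closure. It sets out from ynal 23: the ring closure is run as in step 15 and the (13R)-triethylsilyl ether F1 is separated. F1 is desilylated with HF·pyridine to the (13R)-alcohol F2. F2 is esterified under Mitsunobu conditions (acetic acid, PPh3, diisopropyl azodicarboxylate, toluene, 0 °C), which should give the acetate with inversion. The fallback comes back to the route at target 26.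

Step 13. Osmylation may also take the trisubstituted C3=C4 alkene, so that the allyl group is not cleaved cleanly. The fallback brings in the two-carbon arm already at the aldehyde oxidation level, so no alkene has to be cleaved. It sets out from propargylic alcohol 11: CuI-catalysed (10 mol%) anti-carbomagnesiation with commercial (1,3-dioxolan-2-ylmethyl)magnesium bromide in THF, CO2 capture and citric acid work-up should give the dioxolanylmethyl butenolide F3. Dilute aqueous acetic acid should hydrolyse only the acyclic dimethyl acetal, giving the butenolide aldehyde F4. Still–Gennari olefination of F4 with 20, as in step 12, should give the Z-enoate F5. Hydrolysis of the dioxolane of F5 (aqueous formic acid, or PPTS in wet acetone) comes back to the route at ynal 23.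

Step 7. The oxazaborolidine may discriminate poorly between the alkenyl and alkynyl groups of ynone 10, which would erode the enantiopurity of C2. The fallback is enzymatic kinetic resolution and sets out from racemic carbinol 9, leaving out steps 6 and 7. Burkholderia cepacia lipase and vinyl acetate in hexane/MTBE at 30 °C should, by the usual size rule for lipases (alkenyl arm large, propynyl medium), acylate the (S)-enantiomer. This gives the (S)-acetate F6 beside the unreacted (R)-alcohol F7. F6 is separated and methanolysed (K2CO3, MeOH, 0 °C), which comes back to the route at 11. F7 can be recycled to 9 by MnO2 oxidation to 10 and NaBH4/CeCl3 reduction.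

**Further compounds**
F1 | step 15 | (2S,13R)-13-O-triethylsilyl macrocycle (C13 epimer of 24) | COC(=O)/C1=C\CC/C(C)=C/[C@@H]2OC(=O)C(C)=C2C[C@@H](O[Si](CC)(CC)CC)/C(C)=C/CC1
F2 | step 15 | (2S,13R)-13-hydroxy macrocycle (C13 epimer of 25) | COC(=O)/C1=C\CC/C(C)=C/[C@@H]2OC(=O)C(C)=C2C[C@@H](O)/C(C)=C/CC1
F3 | step 13 | (5S)-5-[(1E)-5,5-dimethoxy-2-methylpent-1-en-1-yl]-4-(1,3-dioxolan-2-ylmethyl)-3-methylfuran-2(5H)-one | COC(OC)CC/C(C)=C/[C@@H]1OC(=O)C(C)=C1CC2OCCO2
F4 | step 13 | (4E)-5-[(2S)-3-(1,3-dioxolan-2-ylmethyl)-4-methyl-5-oxo-2,5-dihydrofuran-2-yl]-4-methylpent-4-enal | O=CCC/C(C)=C/[C@@H]1OC(=O)C(C)=C1CC2OCCO2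
F5 | step 13 | methyl (2Z,6E)-7-[(2S)-3-(1,3-dioxolan-2-ylmethyl)-4-methyl-5-oxo-2,5-dihydrofuran-2-yl]-6-methyl-2-(pent-3-yn-1-yl)hepta-2,6-dienoate | COC(=O)/C(CCC#CC)=C\CC/C(C)=C/[C@@H]1OC(=O)C(C)=C1CC2OCCO2
F6 | step 7 | (4S,5E)-9,9-dimethoxy-6-methylnon-5-en-2-yn-4-yl acetate | COC(OC)CC/C(C)=C/[C@H](OC(C)=O)C#CC
F7 | step 7 | (4R,5E)-9,9-dimethoxy-6-methylnon-5-en-2-yn-4-ol | COC(OC)CC/C(C)=C/[C@@H](O)C#CC
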